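**Retrosynthetic overview**
- The target comes from a bis-silyl-protected tropone by one fluoride deprotection.
- The tropone ring is made last by inserting one CH into the para–meta (C3a–C4) bond of a hexasubstituted spiro-dihydrobenzofuranol; this is the proposed new step.
- C8 is set by ether-directed hydrogenation of a cyclohexene; the spiro-dihydrofuran ring (C11–aryl and C9–O bonds, C9 stereocentre) comes from a Pd-catalysed heteroannulation of an exocyclic 1,3-diene with iodinated atraric acid methyl ester.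
- The diene comes from (S)-carvone: hydration of the isopropenyl group, α'-methylation then α'-allylation (quaternary C10), oxidation of the allyl group to a propanoate, and methylenation of the ketone.
- Ring order: cyclohexane (from carvone), then dihydrofuran (annulation), then benzene-to-tropone ring expansion.

Assumption: locants C5 (CH bearing the hydroxyisopropyl group), C6, C7, C8 (CH–CH3), C9 (spiro carbon), C10 (quaternary carbon) and C11 (ArCH2) are used for the cyclohexane part, arene carbons carry benzofuran locants, "upper face" is the cyclohexane face that carries the ring oxygen in the target, and all reagents written over the arrows are purchased.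

**Step 1**
Reactants: 1 (S)-(+)-carvone
Product: 2 (5S)-5-(2-hydroxypropan-2-yl)-2-methylcyclohex-2-en-1-one
Conditions: Co(acac)2 (20 mol %), PhSiH3, O2 (1 atm), THF, rt
Reagents that add atoms: dioxygen, O=O
Why: Mukaiyama hydration, in which the cobalt hydride transfers a hydrogen atom to the electron-rich 1,1-disubstituted alkene and the tertiary radical is trapped by O2 (Markovnikov alcohol), while the conjugated enone is much less reactive and C5 is untouched.

**Step 2**
Reactants: 2 (5S)-5-(2-hydroxypropan-2-yl)-2-methylcyclohex-2-en-1-one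
Product: 3 (5S)-2-methyl-5-[2-(triethylsilyloxy)propan-2-yl]cyclohex-2-en-1-one
Conditions: Et3SiOTf, 2,6-lutidine, CH2Cl2, −78 → 0 °C
Reagents that add atoms: triethylsilyl trifluoromethanesulfonate, CC[Si](CC)(CC)OS(=O)(=O)C(F)(F)F
Why: Silyl triflate silylation caps the hindered tertiary alcohol, which would otherwise consume base in steps 3 and 4 and compete as a nucleophile in step 10.

**Step 3**
Reactants: 3 (5S)-2-methyl-5-[2-(triethylsilyloxy)propan-2-yl]cyclohex-2-en-1-one
Product: 5 (5S,6R)-2,6-dimethyl-5-[2-(triethylsilyloxy)propan-2-yl]cyclohex-2-en-1-one, via lithium dienolate 4 (not isolated)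
Conditions: LiN(iPr)2, THF, −78 °C; MeI, −78 → 0 °C
Reagents that add atoms: iodomethane, CI
Why: Kinetic α'-deprotonation gives the cross-conjugated dienolate, whose C-methylation (enolate alkylation) occurs mainly anti to the C5 substituent; the new centre is re-enolised in step 4, so its epimer ratio does not matter.

**Step 4**
Reactants: 5 (5S,6R)-2,6-dimethyl-5-[2-(triethylsilyloxy)propan-2-yl]cyclohex-2-en-1-one
Product: 7 (5S,6R)-2,6-dimethyl-6-(prop-2-en-1-yl)-5-[2-(triethylsilyloxy)propan-2-yl]cyclohex-2-en-1-one, via lithium dienolate 6 (not isolated)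
Conditions: LiN(iPr)2, THF, −78 → −20 °C; allyl bromide, DMPU, −78 °C → rt
Reagents that add atoms: allyl bromide, C=CCBr
Why: Second enolate alkylation, in which allyl bromide approaches the dienolate anti to the bulky C5 silyloxyisopropyl group, so the quaternary C10 forms with methyl cis and allyl trans to that group (6R).

**Step 5**
Reactants: 7 (5S,6R)-2,6-dimethyl-6-(prop-2-en-1-yl)-5-[2-(triethylsilyloxy)propan-2-yl]cyclohex-2-en-1-one
Product: 9 (5S,6R)-6-(3-hydroxypropyl)-2,6-dimethyl-5-[2-(triethylsilyloxy)propan-2-yl]cyclohex-2-en-1-one, via B-alkyl-9-BBN adduct 8 (not isolated)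
Conditions: 9-BBN, THF, 0 °C → rt; then H2O2, pH 7 phosphate buffer, 0 °C → rt
Reagents that add atoms: hydrogen peroxide, OO
Why: Anti-Markovnikov hydroboration–oxidation, since 9-BBN adds to the monosubstituted alkene much faster than it reduces the hindered enone carbonyl next to the quaternary carbon, and buffered peroxide avoids nucleophilic epoxidation of the enone.

**Step 6**
Reactants: 9 (5S,6R)-6-(3-hydroxypropyl)-2,6-dimethyl-5-[2-(triethylsilyloxy)propan-2-yl]cyclohex-2-en-1-one
Product: 10 3-[(1R,6S)-1,3-dimethyl-2-oxo-6-[2-(triethylsilyloxy)propan-2-yl]cyclohex-3-en-1-yl]propanoic acid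
Conditions: TEMPO (10 mol %), NaClO2, NaOCl (cat.), MeCN/phosphate buffer pH 6.7, 35 °C
Reagents that add atoms: sodium chlorite NaClO2, [Na+].[O-]Cl=O
Why: TEMPO/chlorite oxidation takes the primary alcohol through the aldehyde to the acid under near-neutral conditions that leave the silyl ether and the enone intact.

**Step 7**
Reactants: 10 3-[(1R,6S)-1,3-dimethyl-2-oxo-6-[2-(triethylsilyloxy)propan-2-yl]cyclohex-3-en-1-yl]propanoic acid
Product: 11 2-(trimethylsilyl)ethyl 3-[(1R,6S)-1,3-dimethyl-2-oxo-6-[2-(triethylsilyloxy)propan-2-yl]cyclohex-3-en-1-yl]propanoate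
Conditions: Me3SiCH2CH2OH, EDC·HCl, DMAP, CH2Cl2, 0 °C → rt
Reagents that add atoms: 2-(trimethylsilyl)ethanol, C[Si](C)(C)CCO
Why: Carbodiimide (Steglich) esterification gives a fluoride-labile ester that keeps the carboxylate from competing as a nucleophile in step 10 and is removed together with the silyl ether in the last step.

**Step 8**
Reactants: 11 2-(trimethylsilyl)ethyl 3-[(1R,6S)-1,3-dimethyl-2-oxo-6-[2-(triethylsilyloxy)propan-2-yl]cyclohex-3-en-1-yl]propanoate
Product: 12 2-(trimethylsilyl)ethyl 3-[(1R,6S)-1,3-dimethyl-2-methylidene-6-[2-(triethylsilyloxy)propan-2-yl]cyclohex-3-en-1-yl]propanoate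
Conditions: Zn, CH2Br2, TiCl4, THF/CH2Cl2, 0 °C → rt
Reagents that add atoms: dibromomethane, BrCBr
Why: Lombardo–Takai methylenation, whose non-basic, oxophilic zinc/titanium methylene reagent olefinates the hindered enone carbonyl without enolisation and does not touch esters, giving the exocyclic 1,3-diene.

**Step 9**
Reactants: 13 methyl 2,4-dihydroxy-3,6-dimethylbenzoate (atraric acid)
Product: 14 methyl 2,4-dihydroxy-5-iodo-3,6-dimethylbenzoate
Conditions: N-iodosuccinimide, TsOH (10 mol %), MeCN, 0 °C → rt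
Reagents that add atoms: N-iodosuccinimide, O=C1CCC(=O)N1I
Why: Electrophilic aromatic iodination can only occur at the single free ring position, which is activated ortho and para by the two hydroxyl groups.

**Step 10**
Reactants: 12 2-(trimethylsilyl)ethyl 3-[(1R,6S)-1,3-dimethyl-2-methylidene-6-[2-(triethylsilyloxy)propan-2-yl]cyclohex-3-en-1-yl]propanoate; 14 methyl 2,4-dihydroxy-5-iodo-3,6-dimethylbenzoate
Product: 15 2-(trimethylsilyl)ethyl 3-[(2S,5'S,6'R)-6-hydroxy-5-(methoxycarbonyl)-2',4,6',7-tetramethyl-5'-[2-(triethylsilyloxy)propan-2-yl]-3H-spiro[1-benzofuran-2,1'-cyclohex[2]en]-6'-yl]propanoate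
Conditions: Pd(OAc)2 (10 mol %), n-Bu4NCl, NaHCO3, DMF, 80 °C
Reagents that add atoms: none
Why: Larock heteroannulation of a 1,3-diene, in which oxidative addition of the aryl iodide to zerovalent palladium, aryl transfer to the terminal CH2 (C11) and capture of the allylpalladium at its fully substituted end (C9) by the ortho phenoxide build the spiro dihydrobenzofuran; palladium adds, and the tethered oxygen closes, on the face anti to the pseudo-axial C10 methyl, which sets C9 as S.

**Step 11**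
Reactants: 15 2-(trimethylsilyl)ethyl 3-[(2S,5'S,6'R)-6-hydroxy-5-(methoxycarbonyl)-2',4,6',7-tetramethyl-5'-[2-(triethylsilyloxy)propan-2-yl]-3H-spiro[1-benzofuran-2,1'-cyclohex[2]en]-6'-yl]propanoate
Product: 16 2-(trimethylsilyl)ethyl 3-[(2S,2'R,5'S,6'R)-6-hydroxy-5-(methoxycarbonyl)-2',4,6',7-tetramethyl-5'-[2-(triethylsilyloxy)propan-2-yl]-3H-spiro[1-benzofuran-2,1'-cyclohexan]-6'-yl]propanoate
Conditions: [Ir(cod)(PCy3)(py)]PF6 (10 mol %), H2 (1 atm), CH2Cl2, rt
Reagents that add atoms: none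
Why: Directed homogeneous hydrogenation, in which the cationic iridium catalyst binds the ring oxygen and adds H2 to the trisubstituted alkene from the upper face (also the face away from the axial C10 methyl and C11), so the C8 methyl ends cis to the C10 methyl (8R) without allylic C–O hydrogenolysis.

**Step 12**
Reactants: 16 2-(trimethylsilyl)ethyl 3-[(2S,2'R,5'S,6'R)-6-hydroxy-5-(methoxycarbonyl)-2',4,6',7-tetramethyl-5'-[2-(triethylsilyloxy)propan-2-yl]-3H-spiro[1-benzofuran-2,1'-cyclohexan]-6'-yl]propanoate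
Product: 18 2-(trimethylsilyl)ethyl 3-[(2S,2'R,5'S,6'R)-6-(methoxycarbonyl)-2',5,6',8-tetramethyl-7-oxo-5'-[2-(triethylsilyloxy)propan-2-yl]-3,7-dihydrospiro[cyclohepta[b]furan-2,1'-cyclohexan]-6'-yl]propanoate, via dichloromethyl dienone 17 (not isolated)
Conditions: BrCHCl2 (3 equiv), Cs2CO3, fac-Ir(ppy)3 (1 mol %), MeCN, 450 nm LEDs, rt; evaporate; then (Me3Si)3SiH, AIBN (cat.), PhMe, 80 °C
Reagents that add atoms: bromodichloromethane, ClC(Cl)Br
Why: Proposed new method: the excited photocatalyst reduces BrCHCl2 to the electrophilic dichloromethyl radical, which couples with the caesium phenolate (or its persistent, fully substituted phenoxyl radical) at the blocked para carbon C3a, the site of highest charge and spin density (para to O−, ortho to the ring ether oxygen), giving the dearomatised dienone; chlorine abstraction by the silyl radical then gives an α-chloroalkyl radical that closes 3-exo onto the ester-activated enone carbon C4 (not onto the oxygen-bearing, electron-rich C7a) and reopens to the seven-membered ring radical, which expels a chlorine atom to aromatise to the tropone, so one CH is inserted into the C3a–C4 bond and the seven-membered ring is formed; the closest known reaction types are the abnormal Reimer–Tiemann para-dichloromethylation of para-substituted phenols, para coupling of hindered phenoxyl radicals with carbon radicals, and the Bu3SnH-mediated (Dowd–Beckwith type) ring expansion of 4-(dichloromethyl)cyclohexa-2,5-dienones to tropones.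

**Step 13**
Reactants: 18 2-(trimethylsilyl)ethyl 3-[(2S,2'R,5'S,6'R)-6-(methoxycarbonyl)-2',5,6',8-tetramethyl-7-oxo-5'-[2-(triethylsilyloxy)propan-2-yl]-3,7-dihydrospiro[cyclohepta[b]furan-2,1'-cyclohexan]-6'-yl]propanoate
Product: 19 3-[(2S,2'R,5'S,6'R)-5'-(2-hydroxypropan-2-yl)-6-(methoxycarbonyl)-2',5,6',8-tetramethyl-7-oxo-3,7-dihydrospiro[cyclohepta[b]furan-2,1'-cyclohexan]-6'-yl]propanoic acid
Conditions: Bu4NF, THF, rt → 40 °C; then dilute aq. HCl to pH 3
Reagents that add atoms: none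
Why: Fluoride attacks silicon in both protecting groups (β-elimination of the 2-silylethyl ester and cleavage of the triethylsilyl ether), conditions that leave the hindered tropone methyl ester, the tertiary spiro ether and all four stereocentres untouched.

**Compound list**
1 | (S)-(+)-carvone | O=C1C(C)=CC[C@H](C(C)=C)C1 | starting material
2 | (5S)-5-(2-hydroxypropan-2-yl)-2-methylcyclohex-2-en-1-one | O=C1C(C)=CC[C@H](C(C)(C)O)C1 | intermediate
3 | (5S)-2-methyl-5-[2-(triethylsilyloxy)propan-2-yl]cyclohex-2-en-1-one | O=C1C(C)=CC[C@H](C(C)(C)O[Si](CC)(CC)CC)C1 | intermediate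
4 | lithium (3S)-6-methyl-3-[2-(triethylsilyloxy)propan-2-yl]cyclohexa-1,5-dien-1-olate (not isolated) | [Li]OC1=C[C@@H](C(C)(C)O[Si](CC)(CC)CC)CC=C1C | intermediate
5 | (5S,6R)-2,6-dimethyl-5-[2-(triethylsilyloxy)propan-2-yl]cyclohex-2-en-1-one (major 5,6-trans epimer) | O=C1C(C)=CC[C@H](C(C)(C)O[Si](CC)(CC)CC)[C@H]1C | intermediate
6 | lithium (3S)-2,6-dimethyl-3-[2-(triethylsilyloxy)propan-2-yl]cyclohexa-1,5-dien-1-olate (not isolated) | [Li]OC1=C(C)[C@@H](C(C)(C)O[Si](CC)(CC)CC)CC=C1C | intermediate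
7 | (5S,6R)-2,6-dimethyl-6-(prop-2-en-1-yl)-5-[2-(triethylsilyloxy)propan-2-yl]cyclohex-2-en-1-one | O=C1C(C)=CC[C@H](C(C)(C)O[Si](CC)(CC)CC)[C@@]1(C)CC=C | intermediate
8 | (5S,6R)-6-[3-(9-borabicyclo[3.3.1]nonan-9-yl)propyl]-2,6-dimethyl-5-[2-(triethylsilyloxy)propan-2-yl]cyclohex-2-en-1-one (not isolated) | O=C1C(C)=CC[C@H](C(C)(C)O[Si](CC)(CC)CC)[C@@]1(C)CCCB1C2CCCC1CCC2 | intermediate
9 | (5S,6R)-6-(3-hydroxypropyl)-2,6-dimethyl-5-[2-(triethylsilyloxy)propan-2-yl]cyclohex-2-en-1-one | O=C1C(C)=CC[C@H](C(C)(C)O[Si](CC)(CC)CC)[C@@]1(C)CCCO | intermediate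
10 | 3-[(1R,6S)-1,3-dimethyl-2-oxo-6-[2-(triethylsilyloxy)propan-2-yl]cyclohex-3-en-1-yl]propanoic acid | O=C1C(C)=CC[C@H](C(C)(C)O[Si](CC)(CC)CC)[C@@]1(C)CCC(=O)O | intermediate
11 | 2-(trimethylsilyl)ethyl 3-[(1R,6S)-1,3-dimethyl-2-oxo-6-[2-(triethylsilyloxy)propan-2-yl]cyclohex-3-en-1-yl]propanoate | O=C1C(C)=CC[C@H](C(C)(C)O[Si](CC)(CC)CC)[C@@]1(C)CCC(=O)OCC[Si](C)(C)C | intermediate
12 | 2-(trimethylsilyl)ethyl 3-[(1R,6S)-1,3-dimethyl-2-methylidene-6-[2-(triethylsilyloxy)propan-2-yl]cyclohex-3-en-1-yl]propanoate | C=C1C(C)=CC[C@H](C(C)(C)O[Si](CC)(CC)CC)[C@@]1(C)CCC(=O)OCC[Si](C)(C)C | intermediate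
13 | methyl 2,4-dihydroxy-3,6-dimethylbenzoate (atraric acid) | COC(=O)c1c(C)cc(O)c(C)c1O | starting material
14 | methyl 2,4-dihydroxy-5-iodo-3,6-dimethylbenzoate | COC(=O)c1c(C)c(I)c(O)c(C)c1O | intermediate
15 | 2-(trimethylsilyl)ethyl 3-[(2S,5'S,6'R)-6-hydroxy-5-(methoxycarbonyl)-2',4,6',7-tetramethyl-5'-[2-(triethylsilyloxy)propan-2-yl]-3H-spiro[1-benzofuran-2,1'-cyclohex[2]en]-6'-yl]propanoate | COC(=O)c1c(C)c2c(c(C)c1O)O[C@@]1(C2)C(C)=CC[C@H](C(C)(C)O[Si](CC)(CC)CC)[C@@]1(C)CCC(=O)OCC[Si](C)(C)C | intermediate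
16 | 2-(trimethylsilyl)ethyl 3-[(2S,2'R,5'S,6'R)-6-hydroxy-5-(methoxycarbonyl)-2',4,6',7-tetramethyl-5'-[2-(triethylsilyloxy)propan-2-yl]-3H-spiro[1-benzofuran-2,1'-cyclohexan]-6'-yl]propanoate | COC(=O)c1c(C)c2c(c(C)c1O)O[C@@]1(C2)[C@H](C)CC[C@H](C(C)(C)O[Si](CC)(CC)CC)[C@@]1(C)CCC(=O)OCC[Si](C)(C)C | intermediate
17 | 2-(trimethylsilyl)ethyl 3-[(2S,2'R,5'S,6'R)-3a-(dichloromethyl)-5-(methoxycarbonyl)-2',4,6',7-tetramethyl-6-oxo-5'-[2-(triethylsilyloxy)propan-2-yl]-3a,6-dihydro-3H-spiro[1-benzofuran-2,1'-cyclohexan]-6'-yl]propanoate (either configuration at C3a, a centre lost on ring expansion; not isolated) | COC(=O)C1=C(C)C2(C(Cl)Cl)C(=C(C)C1=O)O[C@@]1(C2)[C@H](C)CC[C@H](C(C)(C)O[Si](CC)(CC)CC)[C@@]1(C)CCC(=O)OCC[Si](C)(C)C | intermediate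
18 | 2-(trimethylsilyl)ethyl 3-[(2S,2'R,5'S,6'R)-6-(methoxycarbonyl)-2',5,6',8-tetramethyl-7-oxo-5'-[2-(triethylsilyloxy)propan-2-yl]-3,7-dihydrospiro[cyclohepta[b]furan-2,1'-cyclohexan]-6'-yl]propanoate | COC(=O)c1c(C)cc2c(c(C)c1=O)O[C@@]1(C2)[C@H](C)CC[C@H](C(C)(C)O[Si](CC)(CC)CC)[C@@]1(C)CCC(=O)OCC[Si](C)(C)C | intermediate
19 | 3-[(2S,2'R,5'S,6'R)-5'-(2-hydroxypropan-2-yl)-6-(methoxycarbonyl)-2',5,6',8-tetramethyl-7-oxo-3,7-dihydrospiro[cyclohepta[b]furan-2,1'-cyclohexan]-6'-yl]propanoic acid (CNP0448476.4; C5 S, C8 R, C9 S, C10 R) | COC(=O)c1c(C)cc2c(c(C)c1=O)O[C@@]1(C2)[C@H](C)CC[C@H](C(C)(C)O)[C@@]1(C)CCC(=O)O | target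

**Totals**
Total step count: 13. Longest linear sequence: 12 steps (steps 1–8 and 10–13, from (S)-carvone).

**Three steps most likely to fail**

Step 12 (the proposed new CH insertion). The radical may couple at C7 or at oxygen instead of C3a, the phenoxyl radical may lose a C3 hydrogen to give a quinone methide, or the ring expansion may go towards C7a. The fallback sets out from 16 and comes back at 18 using known two-electron chemistry with isolation of the intermediate. Dichlorocarbene, generated from CHCl3 with 50% aq. NaOH and BnEt3NCl at 0 °C, attacks the phenolate at the blocked para carbon (abnormal Reimer–Tiemann reaction), and dienone 17 is isolated by chromatography. Heating 17 with Bu3SnH and AIBN in benzene at 80 °C then effects the known radical ring expansion with loss of chlorine to tropone 18. This fallback makes no compound outside the list.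

Step 10 (heteroannulation). The hindered diene may undergo β-hydride elimination to a Heck-type triene, or the oxygen may close on the lower face to give the C9 epimer. The fallback sets out from enone ester 11 and iodide 14 and comes back at 15; it forms the C11–aryl bond by cross-coupling and the C9–O bond by a separate cationic cyclisation.
- Enone 11 has no α'-hydrogen, so KN(SiMe3)2 and PhNTf2 (THF, −78 °C) deprotonate at the γ-carbon and give 2-(trimethylsilyl)ethyl 3-[(1R,6S)-1,3-dimethyl-6-[2-(triethylsilyloxy)propan-2-yl]-2-(trifluoromethylsulfonyloxy)cyclohexa-2,4-dien-1-yl]propanoate F1.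
- Iodide 14 is coupled with bis[(pinacolato)boryl]methane (Pd(PtBu3)2, KOH, dioxane/H2O, rt) to methyl 2,4-dihydroxy-3,6-dimethyl-5-[(4,4,5,5-tetramethyl-1,3,2-dioxaborolan-2-yl)methyl]benzoate F2.
- B-benzyl Suzuki–Miyaura coupling of F1 and F2 (Pd(dppf)Cl2, K3PO4, dioxane/H2O, 60 °C) gives 2-(trimethylsilyl)ethyl 3-[(1R,6S)-2-{[2,4-dihydroxy-5-(methoxycarbonyl)-3,6-dimethylphenyl]methyl}-1,3-dimethyl-6-[2-(triethylsilyloxy)propan-2-yl]cyclohexa-2,4-dien-1-yl]propanoate F3.
- Catalytic camphorsulfonic acid (CH2Cl2, 0 °C) protonates the diene at C6, and the ortho phenol closes on the allyl cation at C9 from the face anti to the axial C10 methyl to give 15.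

Step 11 (hydrogenation). The catalyst may be deactivated by the phenol or the hindered alkene may not react. The fallback sets out from 15 and comes back at 16; it replaces catalytic hydrogenation by hydroboration and radical deoxygenation, which cannot cleave the allylic C–O bond.
- BH3·SMe2 (THF, 0 °C), then NaBO3·4H2O, adds boron to C7 and hydrogen to C8 from the upper face and gives 2-(trimethylsilyl)ethyl 3-[(2S,2'R,3'S,5'S,6'R)-3',6-dihydroxy-5-(methoxycarbonyl)-2',4,6',7-tetramethyl-5'-[2-(triethylsilyloxy)propan-2-yl]-3H-spiro[1-benzofuran-2,1'-cyclohexan]-6'-yl]propanoate F4.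
- 1,1'-Thiocarbonyldiimidazole and DMAP (ClCH2CH2Cl, 60 °C) acylate the secondary alcohol (the hydrogen-bonded salicylate hydroxyl is left alone) and give 2-(trimethylsilyl)ethyl 3-[(2S,2'R,3'S,5'S,6'R)-6-hydroxy-3'-(imidazole-1-carbothioyloxy)-5-(methoxycarbonyl)-2',4,6',7-tetramethyl-5'-[2-(triethylsilyloxy)propan-2-yl]-3H-spiro[1-benzofuran-2,1'-cyclohexan]-6'-yl]propanoate F5.
- Bu3SnH and AIBN (PhMe, 90 °C) remove the oxygen (Barton–McCombie deoxygenation) and give 16.

**Further compounds**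
F1 | step 10 | 2-(trimethylsilyl)ethyl 3-[(1R,6S)-1,3-dimethyl-6-[2-(triethylsilyloxy)propan-2-yl]-2-(trifluoromethylsulfonyloxy)cyclohexa-2,4-dien-1-yl]propanoate | FC(F)(F)S(=O)(=O)OC1=C(C)C=C[C@H](C(C)(C)O[Si](CC)(CC)CC)[C@@]1(C)CCC(=O)OCC[Si](C)(C)C
F2 | step 10 | methyl 2,4-dihydroxy-3,6-dimethyl-5-[(4,4,5,5-tetramethyl-1,3,2-dioxaborolan-2-yl)methyl]benzoate | COC(=O)c1c(C)c(CB2OC(C)(C)C(C)(C)O2)c(O)c(C)c1O
F3 | step 10 | 2-(trimethylsilyl)ethyl 3-[(1R,6S)-2-{[2,4-dihydroxy-5-(methoxycarbonyl)-3,6-dimethylphenyl]methyl}-1,3-dimethyl-6-[2-(triethylsilyloxy)propan-2-yl]cyclohexa-2,4-dien-1-yl]propanoate | COC(=O)c1c(C)c(CC2=C(C)C=C[C@H](C(C)(C)O[Si](CC)(CC)CC)[C@@]2(C)CCC(=O)OCC[Si](C)(C)C)c(O)c(C)c1O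
F4 | step 11 | 2-(trimethylsilyl)ethyl 3-[(2S,2'R,3'S,5'S,6'R)-3',6-dihydroxy-5-(methoxycarbonyl)-2',4,6',7-tetramethyl-5'-[2-(triethylsilyloxy)propan-2-yl]-3H-spiro[1-benzofuran-2,1'-cyclohexan]-6'-yl]propanoate | COC(=O)c1c(C)c2c(c(C)c1O)O[C@@]1(C2)[C@H](C)[C@@H](O)C[C@H](C(C)(C)O[Si](CC)(CC)CC)[C@@]1(C)CCC(=O)OCC[Si](C)(C)C
F5 | step 11 | 2-(trimethylsilyl)ethyl 3-[(2S,2'R,3'S,5'S,6'R)-6-hydroxy-3'-(imidazole-1-carbothioyloxy)-5-(methoxycarbonyl)-2',4,6',7-tetramethyl-5'-[2-(triethylsilyloxy)propan-2-yl]-3H-spiro[1-benzofuran-2,1'-cyclohexan]-6'-yl]propanoate | COC(=O)c1c(C)c2c(c(C)c1O)O[C@@]1(C2)[C@H](C)[C@@H](OC(=S)n3ccnc3)C[C@H](C(C)(C)O[Si](CC)(CC)CC)[C@@]1(C)CCC(=O)OCC[Si](C)(C)C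
F0 | step 12 | none | none
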